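**Retrosynthetic overview**
1. Endgame: the target comes from phenol desilylation after a double Swern oxidation of the 11,12-diol. The coumarate is attached to the 1β-OH of drim-7-ene-1β,11-diol (O11 silylated). O12 comes from SeO2 allylic oxidation, C11 from Peterson methylenation and hydroboration of a C9 ketone, and 1β-OH from a C1 ketone.
2. Key disconnection: ring A of the resulting 11-nordrim-7-ene-1,9-dione is opened at C3–C4 to give a monocyclic 6-acryloyl-6-methylcarvone. In the forward sense, iron-hydride hydrogen-atom transfer turns the isopropenyl group into the C4 radical, which closes ring A on C3.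
3. Chiral pool: this precursor is (R)-carvone + MeI + acrolein. All ten carvone carbons are kept (its ring is ring B, C5–C10; ring methyl = C12; isopropenyl = C4/C13/C14). Its single stereocentre (C5) relays to C10 and then to C1 and C9.
4. Enabling feature: the quaternary C4 of ring A, with its two methyl groups, hangs on ring-B carbon C5 and stands 1,4 to the oxygen-bearing C1. With C1 as a ketone, C2=C3 is an acceptor whose β-carbon C3 is polarity-matched to a tertiary C4 radical, and that radical is an isopropenyl group plus one hydrogen atom.
5. Ring order: ring B is bought with carvone, ring A is closed in step 4, and no other ring is made.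

Key step: step 4

Remark: drimane numbering is used for all intermediates (ring A = C1–C5 and C10; ring B = C5–C10; C11 on C9, C12 on C8, C13/C14 on C4, C15 on C10). α/β refer to the usual drawing with the C10 methyl group β.

**Step 1**
Reactants: 1 (R)-(–)-carvone
Product: 3 (5R)-2,6-dimethyl-5-(prop-1-en-2-yl)cyclohex-2-en-1-one (6-methylcarvone; both C6 epimers), via lithium dienolate 2 (not isolated)
Conditions: LiN(i-Pr)2 (LDA), THF, −78 °C; MeI, −78 to 0 °C
Reagents that add atoms: iodomethane CI
Why: Kinetic α′-deprotonation gives the cross-conjugated dienolate, and its C-methylation (enolate alkylation) installs the future C15 methyl group on C10; the new centre needs no control because step 2 makes it planar again.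

**Step 2**
Reactants: 3 6-methylcarvone; 4 acrolein
Product: 6 (5S,6R)-6-(1-hydroxyprop-2-en-1-yl)-2,6-dimethyl-5-(prop-1-en-2-yl)cyclohex-2-en-1-one (both carbinol epimers), via lithium enolate 5 (not isolated)
Conditions: LiN(i-Pr)2, THF, −78 to 0 °C, then −78 °C; acrolein, −78 °C; AcOH quench at −78 °C
Reagents that add atoms: none
Why: Aldol addition of the planar tetrasubstituted enolate 5, which acrolein should approach anti to the neighbouring C5 isopropenyl group (as in alkylations of 6-substituted carvone enolates), so that C1 stands trans to C4 and the C10 methyl group is β; the carbinol configuration is irrelevant because it is oxidised next.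

**Step 3**
Reactants: 6 aldol adduct
Product: 7 (5S,6R)-6-acryloyl-2,6-dimethyl-5-(prop-1-en-2-yl)cyclohex-2-en-1-one
Conditions: Dess–Martin periodinane, CH2Cl2, 0 °C to rt
Reagents that add atoms: none
Why: Dess–Martin oxidation of a secondary allylic alcohol under non-basic conditions avoids retro-aldol cleavage and converges both carbinol epimers on one vinyl ketone, and the quaternary C10 cannot epimerise.

**Step 4**
Reactants: 7 acryloyl ketone
Product: 10 11-nordrim-7-ene-1,9-dione (trans-fused; 5α-H; 10β-Me; 5S,10R), via tertiary C4 radical 8 (not isolated), via cyclised C2 radical 9 (not isolated)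
Conditions: Fe(acac)3 (0.3 equiv), PhSiH3 (2.5 equiv), degassed EtOH (0.02 M), 60 °C
Reagents that add atoms: none
Why: Fe(acac)3 and PhSiH3 form an iron hydride that transfers a hydrogen atom to the CH2 terminus of the electron-rich 1,1-disubstituted isopropenyl group (Markovnikov MHAT), which creates the second geminal methyl group and the nucleophilic tertiary radical 8 on C4; 8 adds to the unsubstituted β-carbon C3 of the acryloyl group, and the electrophilic α-keto radical 9 is reduced by divalent iron to an enolate that ethanol protonates at C2, returning trivalent iron. The closest known reaction type is the iron-catalysed reductive olefin coupling (MHAT-initiated Giese addition) in its intramolecular form. Ring A closes in the 6-endo-trig mode, preferred over 5-exo because attack at C2 would be polarity-mismatched, would hit the substituted end of the acceptor and would leave an unstabilised primary radical. No new stereocentre is created (C4 carries two methyl groups; C2 and C3 are CH2), and the trans ring fusion follows from the trans relation of C4 on C5 and C1 on C10 set in step 2, both groups being equatorial in the reacting half-chair. The step needs hydrogen-atom transfer to one alkene out of three, which is secured because the isopropenyl group is the only electron-rich and unhindered one and because the C4 radical cannot usefully reach C7 or C8 (four-membered ring or 5-endo closure). In one operation it should deliver the C3–C4 bond, the quaternary C4 next to the C5/C10 array, and the whole trans-decalin with a saturated C1 ketone and a conjugated C9 ketone that later steps can tell apart.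

**Step 5**
Reactants: 10 bicyclic dione
Product: 11 1β-hydroxy-11-nordrim-7-en-9-one (1R,5S,10R)
Conditions: NaBH4, MeOH/CH2Cl2 1:1, −78 °C
Reagents that add atoms: none
Why: Chemoselective borohydride reduction of the saturated C1 ketone beside the less electrophilic conjugated C9 ketone (the selectivity known from the Wieland–Miescher ketone), with hydride arriving on the α face anti to the axial C10 methyl group to give the equatorial 1β-alcohol.

**Step 6**
Reactants: 11 hydroxy enone
Product: 13 drima-7,9(11)-dien-1β-ol, via β-hydroxysilane 12 (not isolated)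
Conditions: Me3SiCH2Li, CeCl3, THF, −78 to 0 °C; aq NH4Cl; crude 12, KH, THF, 0 °C to rt
Reagents that add atoms: (trimethylsilyl)methyllithium [Li]C[Si](C)(C)C
Why: Peterson olefination, in which the small, weakly basic organocerium reagent should add 1,2 to the hindered non-enolisable C9 ketone at a temperature where the C1 alkoxide does not undergo retro-aldol cleavage, and syn-elimination of the potassium alkoxide places the alkene regiospecifically at C9=C11 without acid that could isomerise the diene.

**Step 7**
Reactants: 13 dienol
Product: 15 drim-7-ene-1β,11-diol (5α-H; 9α-H; 10β-Me), via bis(9-BBN) adduct 14 (not isolated)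
Conditions: 9-BBN (3 equiv), THF, 0 to 50 °C; then NaOH, H2O2, 0 °C
Reagents that add atoms: hydrogen peroxide OO
Why: Hydroboration–oxidation, in which 9-BBN should place boron only on the terminal CH2 (C11) and leave the trisubstituted C7=C8 bond, while hydrogen is delivered to C9 from the α face opposite the axial C10 methyl group and so sets 9α-H with an equatorial 9β-CH2OH.

**Step 8**
Reactants: 15 diol
Product: 16 11-(tert-butyldimethylsilyloxy)drim-7-en-1β-ol
Conditions: TBSCl (1.1 equiv), imidazole, CH2Cl2, 0 °C
Reagents that add atoms: tert-butyldimethylsilyl chloride CC(C)(C)[Si](C)(C)Cl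
Why: Silyl ether protection that should take only the primary C11 alcohol, because the secondary 1β-OH is neopentyl and far slower on steric grounds.

**Step 9**
Reactants: 17 (E)-p-coumaric acid
Product: 19 (E)-3-[4-(tert-butyldimethylsilyloxy)phenyl]prop-2-enoic acid, via bis-silyl derivative 18 (not isolated)
Conditions: TBSCl (2.3 equiv), imidazole, DMF, rt; then AcOH/THF/H2O, rt
Reagents that add atoms: tert-butyldimethylsilyl chloride CC(C)(C)[Si](C)(C)Cl
Why: Exhaustive silylation followed by selective hydrolysis of the much more labile silyl ester leaves the phenol masked, the acid free and the E alkene unchanged.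

**Step 10**
Reactants: 16 mono-silyl ether; 19 protected coumaric acid
Product: 21 1β-[(E)-4-(tert-butyldimethylsilyloxy)cinnamoyloxy]-11-(tert-butyldimethylsilyloxy)drim-7-ene, via mixed anhydride 20 (not isolated)
Conditions: 19, 2,4,6-trichlorobenzoyl chloride, Et3N, toluene, rt; then 16, DMAP, toluene, rt to 60 °C
Reagents that add atoms: none
Why: Yamaguchi esterification, in which DMAP attacks the less hindered cinnamoyl carbonyl of 20 and the acylpyridinium ion acylates the hindered equatorial 1β-OH with retention at C1.

**Step 11**
Reactants: 21 ester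
Product: 23 12-hydroxy derivative of 21 (C8–CH2OH), via enal 22 (not isolated)
Conditions: SeO2 (0.5 equiv), t-BuOOH, CH2Cl2, 0 °C to rt; crude, NaBH4, CeCl3·7H2O, MeOH, −20 °C
Reagents that add atoms: tert-butyl hydroperoxide CC(C)(C)OO; selenium dioxide O=[Se]=O
Why: SeO2 allylic oxidation (ene reaction, then [2,3]-sigmatropic shift) acts at the more substituted alkene terminus C8 and there should prefer the methyl group C12 (cis to H-7) over the hindered methine C9, as is usual for drimenyl esters, and Luche reduction converges the alcohol/enal mixture on 23 without touching the cinnamate.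

**Step 12**
Reactants: 23 allylic alcohol
Product: 24 1β-[(E)-4-(tert-butyldimethylsilyloxy)cinnamoyloxy]drim-7-ene-11,12-diol
Conditions: camphorsulfonic acid (0.1 equiv), MeOH/CH2Cl2, 0 °C
Reagents that add atoms: none
Why: Acid-catalysed methanolysis cleaves a primary alkyl silyl ether much faster than an aryl silyl ether (the reverse of the order under base or fluoride) and is too mild for acyl migration.

**Step 13**
Reactants: 24 diol
Product: 25 1β-[(E)-4-(tert-butyldimethylsilyloxy)cinnamoyloxy]drim-7-ene-11,12-dial
Conditions: (COCl)2, DMSO, CH2Cl2, −78 °C; Et3N, −78 to −30 °C; pH 7 buffer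
Reagents that add atoms: none
Why: Double Swern oxidation, in which both hydroxyl groups are activated before base is added so that no lactol can form, and the cold, short amine stage is the established way to reach the 7-ene-11,12-dial unit without epimerising C9.

**Step 14**
Reactants: 25 silylated dialdehyde
Product: 26 1β-[(E)-p-coumaroyloxy]polygodial (1R,5S,9R,10S; CNP0187624.1)
Conditions: HF·pyridine, pyridine, THF, 0 °C to rt
Reagents that add atoms: none
Why: Fluoride-driven Si–O cleavage in a mildly acidic buffer frees the phenol and avoids the basic conditions that would epimerise C9 or cleave the ester.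

**Compound list**
1 | (R)-(–)-carvone | CC1=CC[C@H](CC1=O)C(C)=C | starting material
2 | lithium cross-conjugated dienolate of 1 | [Li]OC1=C[C@H](C(C)=C)CC=C1C | intermediate
3 | (5R)-6-methylcarvone (C6 epimers) | CC1C(=O)C(C)=CC[C@H]1C(C)=C | intermediate
4 | acrolein | C=CC=O | starting material
5 | lithium enolate of 3 | [Li]OC1=C(C)[C@H](C(C)=C)CC=C1C | intermediate
6 | (5S,6R)-aldol adduct (carbinol epimers) | C=CC(O)[C@]1(C)C(=O)C(C)=CC[C@H]1C(C)=C | intermediate
7 | (5S,6R)-6-acryloyl-6-methylcarvone | C=CC(=O)[C@]1(C)C(=O)C(C)=CC[C@H]1C(C)=C | intermediate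
8 | tertiary C4 radical | C=CC(=O)[C@]1(C)C(=O)C(C)=CC[C@H]1[C](C)C | intermediate
9 | cyclised C2 (α-keto) radical | CC1(C)C[CH]C(=O)[C@]2(C)C(=O)C(C)=CC[C@@H]12 | intermediate
10 | 11-nordrim-7-ene-1,9-dione | CC1(C)CCC(=O)[C@]2(C)C(=O)C(C)=CC[C@@H]12 | intermediate
11 | 1β-hydroxy-11-nordrim-7-en-9-one | CC1(C)CC[C@@H](O)[C@]2(C)C(=O)C(C)=CC[C@@H]12 | intermediate
12 | 9-hydroxy-11-(trimethylsilyl)drim-7-en-1β-ol (C9 configuration of no consequence) | CC1(C)CC[C@@H](O)[C@]2(C)C(O)(C[Si](C)(C)C)C(C)=CC[C@@H]12 | intermediate
13 | drima-7,9(11)-dien-1β-ol | CC1(C)CC[C@@H](O)[C@]2(C)C(=C)C(C)=CC[C@@H]12 | intermediate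
14 | O1,C11-bis(9-borabicyclo[3.3.1]nonan-9-yl) adduct | CC1(C)CC[C@@H](OB3C4CCCC3CCC4)[C@]2(C)[C@@H](CB3C4CCCC3CCC4)C(C)=CC[C@@H]12 | intermediate
15 | drim-7-ene-1β,11-diol | CC1(C)CC[C@@H](O)[C@]2(C)[C@@H](CO)C(C)=CC[C@@H]12 | intermediate
16 | 11-(tert-butyldimethylsilyloxy)drim-7-en-1β-ol | CC1(C)CC[C@@H](O)[C@]2(C)[C@@H](CO[Si](C)(C)C(C)(C)C)C(C)=CC[C@@H]12 | intermediate
17 | (E)-p-coumaric acid | OC(=O)/C=C/c1ccc(O)cc1 | starting material
18 | silyl ester/silyl ether of 17 | CC(C)(C)[Si](C)(C)OC(=O)/C=C/c1ccc(O[Si](C)(C)C(C)(C)C)cc1 | intermediate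
19 | (E)-4-(tert-butyldimethylsilyloxy)cinnamic acid | OC(=O)/C=C/c1ccc(O[Si](C)(C)C(C)(C)C)cc1 | intermediate
20 | mixed 2,4,6-trichlorobenzoic anhydride of 19 | CC(C)(C)[Si](C)(C)Oc1ccc(/C=C/C(=O)OC(=O)c2c(Cl)cc(Cl)cc2Cl)cc1 | intermediate
21 | 1β-cinnamate, 11-silyl ether | CC1(C)CC[C@@H](OC(=O)/C=C/c3ccc(O[Si](C)(C)C(C)(C)C)cc3)[C@]2(C)[C@@H](CO[Si](C)(C)C(C)(C)C)C(C)=CC[C@@H]12 | intermediate
22 | 12-al of 21 | CC1(C)CC[C@@H](OC(=O)/C=C/c3ccc(O[Si](C)(C)C(C)(C)C)cc3)[C@]2(C)[C@@H](CO[Si](C)(C)C(C)(C)C)C(C=O)=CC[C@@H]12 | intermediate
23 | 12-ol of 21 | CC1(C)CC[C@@H](OC(=O)/C=C/c3ccc(O[Si](C)(C)C(C)(C)C)cc3)[C@]2(C)[C@@H](CO[Si](C)(C)C(C)(C)C)C(CO)=CC[C@@H]12 | intermediate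
24 | 11,12-diol, phenol silylated | CC1(C)CC[C@@H](OC(=O)/C=C/c3ccc(O[Si](C)(C)C(C)(C)C)cc3)[C@]2(C)[C@@H](CO)C(CO)=CC[C@@H]12 | intermediate
25 | 11,12-dial, phenol silylated | CC1(C)CC[C@@H](OC(=O)/C=C/c3ccc(O[Si](C)(C)C(C)(C)C)cc3)[C@]2(C)[C@@H](C=O)C(C=O)=CC[C@@H]12 | intermediate
26 | 1β-[(E)-p-coumaroyloxy]polygodial | CC1(C)CC[C@@H](OC(=O)/C=C/c2ccc(O)cc2)[C@]2(C)[C@@H](C=O)C(C=O)=CC[C@@H]12 | target

**Step count**
Total steps: 14. Longest linear sequence: 13 (steps 1–8 and 10–14; step 9 is a one-step side branch).

**Steps most likely to fail**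

Step 6. Addition may stall because C9 is flanked by the quaternary C10, the C8 methyl group and the peri C1 alkoxide. The reagent may also turn to conjugate addition at C7, or the C1 alkoxide may open ring A by retro-aldol cleavage.
The fallback sets out from 11 and comes back at 13. It replaces carbanion addition and elimination by a non-basic titanium methylidene transfer on a masked alcohol. TESOTf and 2,6-lutidine (CH2Cl2, −78 °C) should give the triethylsilyl ether F3. Cp2TiMe2 (toluene, 75 °C, dark) should methylenate the ketone through an oxatitanacyclobutane to give the silylated diene F4. Bu4NF (THF, 0 °C) then frees 13.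

Step 4. The vinyl ketone may be consumed by direct hydrogen-atom transfer or oligomerisation, or the tertiary radical may be quenched by a second hydrogen atom before it cyclises.
The fallback sets out from 7 and comes back at 10. It makes the same radical from a preformed halide instead of by hydrogen-atom transfer. HBr (33% in AcOH, CH2Cl2, 0 °C) should add in the Markovnikov sense to the isopropenyl group and in the conjugate sense to the acryloyl group to give the dibromide F1. Et3N (CH2Cl2, 0 °C) removes HBr only from the β-bromo ketone (E1cB) and restores the vinyl ketone in the tertiary bromide F2. Slow addition of Bu3SnH with Et3B/air (toluene, rt) then generates the C4 radical, and the same 6-endo Giese closure should give 10.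

Step 10. Acylation of the neopentyl 1β-OH, crowded further by the peri CH2OTBS group, may be slower than decomposition of the activated acid.
The fallback sets out from 16 and comes back at 21. It builds the cinnamate in two stages from a much smaller acylating agent. Diethylphosphonoacetic acid with DCC (CH2Cl2, rt), which acylates through a slim phosphonoketene, should give the phosphonoacetate F5. A Horner–Wadsworth–Emmons reaction with commercial 4-(tert-butyldimethylsilyloxy)benzaldehyde (LiCl, i-Pr2NEt, MeCN, rt) then forms the E alkene of 21.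

**Further compounds**
F1 | step 4 | (5R,6R)-6-(3-bromopropanoyl)-5-(2-bromopropan-2-yl)-2,6-dimethylcyclohex-2-en-1-one | BrCCC(=O)[C@]1(C)C(=O)C(C)=CC[C@H]1C(C)(C)Br
F2 | step 4 | (5R,6R)-6-acryloyl-5-(2-bromopropan-2-yl)-2,6-dimethylcyclohex-2-en-1-one | C=CC(=O)[C@]1(C)C(=O)C(C)=CC[C@H]1C(C)(C)Br
F3 | step 6 | 1β-(triethylsilyloxy)-11-nordrim-7-en-9-one | CC1(C)CC[C@@H](O[Si](CC)(CC)CC)[C@]2(C)C(=O)C(C)=CC[C@@H]12
F4 | step 6 | 1β-(triethylsilyloxy)drima-7,9(11)-diene | CC1(C)CC[C@@H](O[Si](CC)(CC)CC)[C@]2(C)C(=C)C(C)=CC[C@@H]12
F5 | step 10 | 1β-(diethoxyphosphorylacetoxy)-11-(tert-butyldimethylsilyloxy)drim-7-ene | CC1(C)CC[C@@H](OC(=O)CP(=O)(OCC)OCC)[C@]2(C)[C@@H](CO[Si](C)(C)C(C)(C)C)C(C)=CC[C@@H]12
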